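**Retrosynthetic overview**
- Ring A (the α-alkylidene γ-lactone) is opened to a γ-hydroxy (Z)-enoate; its carbinol comes from oxazaborolidine reduction of a γ-keto (Z)-enoate, so ring A is closed last.
- The Z-trisubstituted enoate is cut by a Still–Gennari olefination into a trienal carrying the butenolide and a γ-keto α-phosphono ester.
- Key disconnection: the C4–C5 bond of that keto phosphonate is made by a Stetter reaction in which prenal acts as an acyl anion toward the β-carbon of an α-phosphonoacrylate.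
- The trienal comes from (2E,6E)-farnesol: terminal epoxide as latent aldehyde, allylic oxidation, vinylogous Horner–Wadsworth–Emmons reaction with a butenolide phosphonate, epoxide cleavage.
- Ring B (the butenolide) is formed first, by dibromination and lactonisation of ethyl 3-methylbut-2-enoate.

Assumption: (2E,6E)-farnesol, prenal, ethyl 3-methylbut-2-enoate and methyl bis(2,2,2-trifluoroethyl)phosphonoacetate are taken as commercial; the transient epoxide stereocentre is racemic and is excised later.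

**Step 1**
Reactants: 1 ethyl 3-methylbut-2-enoate
Product: 3 4-(bromomethyl)furan-2(5H)-one, via ethyl 4-bromo-3-(bromomethyl)but-2-enoate 2 (not isolated)
Conditions: NBS (2.2 equiv), AIBN (5 mol %), PhCF3, reflux; filter, concentrate; then neat, 150 °C, EtBr distilled off
Reagents that add atoms: N-bromosuccinimide, O=C1CCC(=O)N1Br
Why: Wohl–Ziegler bromination of both allylic methyl groups is followed by thermal lactonisation of the γ-bromo ester (the bromomethyl group cis to the ester closes ring B with loss of bromoethane); no stereocentre is formed.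

**Step 2**
Reactants: 3 4-(bromomethyl)furan-2(5H)-one
Product: 4 diethyl [(5-oxo-2,5-dihydrofuran-3-yl)methyl]phosphonate
Conditions: P(OEt)3 (1.2 equiv), PhMe, 110 °C
Reagents that add atoms: triethyl phosphite, CCOP(OCC)OCC
Why: Michaelis–Arbuzov reaction of a reactive primary allylic bromide gives the vinylogous phosphonoacetate.

**Step 3**
Reactants: 5 (2E,6E)-farnesol
Product: 7 (2E,6E)-9-(3,3-dimethyloxiran-2-yl)-3,7-dimethylnona-2,6-dien-1-ol (racemic), via (2E,6E)-10-bromo-3,7,11-trimethyldodeca-2,6-diene-1,11-diol 6 (not isolated)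
Conditions: NBS (1.1 equiv), THF/H2O (3:1), 0 °C; then K2CO3, MeOH, rt
Reagents that add atoms: water, O
Why: van Tamelen terminal-selective bromohydrin formation in aqueous THF followed by base-induced epoxide closure marks the terminal alkene as a latent aldehyde; the epoxide carbon is racemic and is removed in step 6.

**Step 4**
Reactants: 7 (2E,6E)-9-(3,3-dimethyloxiran-2-yl)-3,7-dimethylnona-2,6-dien-1-ol
Product: 8 (2E,6E)-9-(3,3-dimethyloxiran-2-yl)-3,7-dimethylnona-2,6-dienal
Conditions: MnO2 (15 equiv), CH2Cl2, rt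
Reagents that add atoms: none
Why: MnO2 oxidises only the allylic alcohol, keeps the 2E geometry and leaves the epoxide untouched (allylic oxidation).

**Step 5**
Reactants: 8 (2E,6E)-9-(3,3-dimethyloxiran-2-yl)-3,7-dimethylnona-2,6-dienal; 4 diethyl [(5-oxo-2,5-dihydrofuran-3-yl)methyl]phosphonate
Product: 9 4-[(1E,3E,7E)-10-(3,3-dimethyloxiran-2-yl)-4,8-dimethyldeca-1,3,7-trien-1-yl]furan-2(5H)-one
Conditions: 4 (1.2 equiv), LiN(SiMe3)2 (1.15 equiv), THF, −78 °C; then 8, −78 → 0 °C
Reagents that add atoms: none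
Why: Vinylogous Horner–Wadsworth–Emmons olefination (cyclic analogue of the 4-phosphonocrotonates used in polyene synthesis) reacts through the phosphorus-bearing carbon and gives the new disubstituted alkene E under thermodynamic control of the oxaphosphetane.

**Step 6**
Reactants: 9 4-[(1E,3E,7E)-10-(3,3-dimethyloxiran-2-yl)-4,8-dimethyldeca-1,3,7-trien-1-yl]furan-2(5H)-one
Product: 10 (4E,8E,10E)-4,8-dimethyl-11-(5-oxo-2,5-dihydrofuran-3-yl)undeca-4,8,10-trienal
Conditions: HIO4·2H2O (1.2 equiv), THF/Et2O, 0 °C, 30 min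
Reagents that add atoms: none
Why: Periodic acid opens the trisubstituted epoxide at its tertiary carbon and cleaves the resulting glycol in one operation (epoxide oxidative cleavage), so the aldehyde keeps the former epoxide oxygen and acetone is lost.

**Step 7**
Reactants: 11 methyl 2-[bis(2,2,2-trifluoroethoxy)phosphoryl]acetate
Product: 14 methyl 2-[bis(2,2,2-trifluoroethoxy)phosphoryl]prop-2-enoate, via methyl 2-[bis(2,2,2-trifluoroethoxy)phosphoryl]-3-(dimethylamino)propanoate 12 (not isolated), via {2-[bis(2,2,2-trifluoroethoxy)phosphoryl]-3-methoxy-3-oxopropyl}trimethylazanium iodide 13 (not isolated)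
Conditions: NaH (1.0 equiv), THF, 0 °C; Me2N=CH2+ I− (1.05 equiv), 0 °C → rt; MeI (3 equiv), rt; aq NaHCO3, cold dilute HCl wash
Reagents that add atoms: N,N-dimethylmethyleneiminium iodide (Eschenmoser's salt), C=[N+](C)C.[I-]
Why: Mannich methylenation of the active methylene compound, N-quaternisation and E1cB loss of trimethylamine give the α-phosphonoacrylate under aprotic, non-nucleophilic conditions that spare the trifluoroethyl phosphonate esters.

**Step 8**
Reactants: 15 3-methylbut-2-enal (prenal); 14 methyl 2-[bis(2,2,2-trifluoroethoxy)phosphoryl]prop-2-enoate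
Product: 16 methyl 2-[bis(2,2,2-trifluoroethoxy)phosphoryl]-6-methyl-4-oxohept-5-enoate (racemic)
Conditions: 3-ethyl-5-(2-hydroxyethyl)-4-methylthiazolium bromide (20 mol %), Et3N (40 mol %), 15 (1.5 equiv), 1,4-dioxane, 70 °C, 14 added over 4 h
Reagents that add atoms: none
Why: Stetter reaction, in which the thiazol-2-ylidene turns prenal into its Breslow intermediate (an acyl anion) that adds through the former formyl carbon (future C5) to the unsubstituted β-carbon (future C4) of the doubly activated acrylate and so joins two normally electrophilic carbons; thiazolium carbenes favour acyl-anion over homoenolate reactivity of enals, the fully substituted β-carbon of prenal disfavours the latter further, and the racemic centre next to phosphorus is destroyed in step 9.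

**Step 9**
Reactants: 16 methyl 2-[bis(2,2,2-trifluoroethoxy)phosphoryl]-6-methyl-4-oxohept-5-enoate; 10 (4E,8E,10E)-4,8-dimethyl-11-(5-oxo-2,5-dihydrofuran-3-yl)undeca-4,8,10-trienal
Product: 17 methyl (2Z,6E,10E,12E)-6,10-dimethyl-2-(4-methyl-2-oxopent-3-en-1-yl)-13-(5-oxo-2,5-dihydrofuran-3-yl)trideca-2,6,10,12-tetraenoate
Conditions: 16 (1.1 equiv), KN(SiMe3)2 (1.05 equiv), 18-crown-6 (4 equiv), THF, −78 °C; then 10, −78 °C
Reagents that add atoms: none
Why: Still–Gennari olefination of an α-substituted bis(trifluoroethyl) phosphonate with an unbranched aliphatic aldehyde gives, by fast irreversible collapse of the kinetic adduct, the Z-trisubstituted enoate with the chain cis to the ester, which is exactly the alkylidene geometry of the target.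

**Step 10**
Reactants: 17 methyl (2Z,6E,10E,12E)-6,10-dimethyl-2-(4-methyl-2-oxopent-3-en-1-yl)-13-(5-oxo-2,5-dihydrofuran-3-yl)trideca-2,6,10,12-tetraenoate
Product: 19 (3Z,5R)-3-[(4E,8E,10E)-4,8-dimethyl-11-(5-oxo-2,5-dihydrofuran-3-yl)undeca-4,8,10-trien-1-ylidene]-5-(2-methylprop-1-en-1-yl)oxolan-2-one, via methyl (2Z,6E,10E,12E)-2-[(2R)-2-hydroxy-4-methylpent-3-en-1-yl]-6,10-dimethyl-13-(5-oxo-2,5-dihydrofuran-3-yl)trideca-2,6,10,12-tetraenoate 18 (not isolated)
Conditions: (S)-2-methyl-CBS-oxazaborolidine (20 mol %), catecholborane (1.8 equiv), PhMe, −78 °C; MeOH quench, aqueous work-up; then PPTS (10 mol %), PhMe, rt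
Reagents that add atoms: none
Why: Corey–Bakshi–Shibata 1,2-reduction of the enone, with the alkenyl group as the large substituent, gives the (R)-allylic alcohol with the (S)-catalyst (same sense as cyclohex-2-enone to (R)-cyclohex-2-enol), and mild acid-catalysed lactonisation onto the methyl ester then closes ring A without touching the Z-alkene or C5.

**Compound list**
1 | ethyl 3-methylbut-2-enoate | CCOC(=O)C=C(C)C | starting material
2 | ethyl 4-bromo-3-(bromomethyl)but-2-enoate | CCOC(=O)C=C(CBr)CBr | intermediate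
3 | 4-(bromomethyl)furan-2(5H)-one | BrCC1=CC(=O)OC1 | intermediate
4 | diethyl [(5-oxo-2,5-dihydrofuran-3-yl)methyl]phosphonate | CCOP(=O)(CC1=CC(=O)OC1)OCC | intermediate
5 | (2E,6E)-3,7,11-trimethyldodeca-2,6,10-trien-1-ol ((2E,6E)-farnesol) | CC(C)=CCC/C(C)=C/CC/C(C)=C/CO | starting material
6 | (2E,6E)-10-bromo-3,7,11-trimethyldodeca-2,6-diene-1,11-diol (racemic) | CC(C)(O)C(Br)CC/C(C)=C/CC/C(C)=C/CO | intermediate
7 | (2E,6E)-9-(3,3-dimethyloxiran-2-yl)-3,7-dimethylnona-2,6-dien-1-ol (racemic) | CC1(C)OC1CC/C(C)=C/CC/C(C)=C/CO | intermediate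
8 | (2E,6E)-9-(3,3-dimethyloxiran-2-yl)-3,7-dimethylnona-2,6-dienal (racemic) | CC1(C)OC1CC/C(C)=C/CC/C(C)=C/C=O | intermediate
9 | 4-[(1E,3E,7E)-10-(3,3-dimethyloxiran-2-yl)-4,8-dimethyldeca-1,3,7-trien-1-yl]furan-2(5H)-one (racemic) | CC1(C)OC1CC/C(C)=C/CC/C(C)=C/C=C/C2=CC(=O)OC2 | intermediate
10 | (4E,8E,10E)-4,8-dimethyl-11-(5-oxo-2,5-dihydrofuran-3-yl)undeca-4,8,10-trienal | O=CCC/C(C)=C/CC/C(C)=C/C=C/C1=CC(=O)OC1 | intermediate
11 | methyl 2-[bis(2,2,2-trifluoroethoxy)phosphoryl]acetate | COC(=O)CP(=O)(OCC(F)(F)F)OCC(F)(F)F | starting material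
12 | methyl 2-[bis(2,2,2-trifluoroethoxy)phosphoryl]-3-(dimethylamino)propanoate (racemic) | COC(=O)C(CN(C)C)P(=O)(OCC(F)(F)F)OCC(F)(F)F | intermediate
13 | {2-[bis(2,2,2-trifluoroethoxy)phosphoryl]-3-methoxy-3-oxopropyl}trimethylazanium iodide (racemic) | COC(=O)C(C[N+](C)(C)C)P(=O)(OCC(F)(F)F)OCC(F)(F)F.[I-] | intermediate
14 | methyl 2-[bis(2,2,2-trifluoroethoxy)phosphoryl]prop-2-enoate | COC(=O)C(=C)P(=O)(OCC(F)(F)F)OCC(F)(F)F | intermediate
15 | 3-methylbut-2-enal (prenal) | CC(C)=CC=O | starting material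
16 | methyl 2-[bis(2,2,2-trifluoroethoxy)phosphoryl]-6-methyl-4-oxohept-5-enoate (racemic) | COC(=O)C(CC(=O)C=C(C)C)P(=O)(OCC(F)(F)F)OCC(F)(F)F | intermediate
17 | methyl (2Z,6E,10E,12E)-6,10-dimethyl-2-(4-methyl-2-oxopent-3-en-1-yl)-13-(5-oxo-2,5-dihydrofuran-3-yl)trideca-2,6,10,12-tetraenoate | CC(C)=CC(=O)C/C(=C/CC/C(C)=C/CC/C(C)=C/C=C/C1=CC(=O)OC1)C(=O)OC | intermediate
18 | methyl (2Z,6E,10E,12E)-2-[(2R)-2-hydroxy-4-methylpent-3-en-1-yl]-6,10-dimethyl-13-(5-oxo-2,5-dihydrofuran-3-yl)trideca-2,6,10,12-tetraenoate | CC(C)=C[C@H](O)C/C(=C/CC/C(C)=C/CC/C(C)=C/C=C/C1=CC(=O)OC1)C(=O)OC | intermediate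
19 | (3Z,5R)-3-[(4E,8E,10E)-4,8-dimethyl-11-(5-oxo-2,5-dihydrofuran-3-yl)undeca-4,8,10-trien-1-ylidene]-5-(2-methylprop-1-en-1-yl)oxolan-2-one | CC(C)=C[C@H]1C/C(=C/CC/C(C)=C/CC/C(C)=C/C=C/C2=CC(=O)OC2)C(=O)O1 | target

**Totals**
Total step count: 10. Longest linear sequence: 6 steps (steps 3, 4, 5, 6, 9, 10, from 5 to 19).

**Three steps most likely to fail, with fallbacks**

Step 8 (Stetter reaction of prenal with 14). The carbene may be trapped by the very electrophilic acrylate, prenal may self-condense, or amine may polymerise 14. The fallback replaces the acyl anion by an enolonium equivalent of mesityl oxide. It sets out from 11 and returns at 16, and makes steps 7 and 8 unnecessary. Commercial mesityl oxide is converted with LiN(iPr)2 and Me3SiCl (THF, −78 °C) into 4-methyl-2-(trimethylsilyloxy)penta-1,3-diene F1. F1 is brominated with NBS (THF, 0 °C) to 1-bromo-4-methylpent-3-en-2-one F2. The sodium salt of 11 (NaH, THF, 0 °C) is then C-alkylated with F2 to give 16.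

Step 10 (reduction of 17 and ring closure). The enantioselectivity may be moderate because both ketone substituents are of similar size, and a poor result cannot be corrected on the final polyene. The fallback moves the stereocentre-forming step to the small fragment and closes ring A before the olefination. It sets out from 16 and returns at 19. Ketone 16 is reduced ((S)-2-methyl-CBS-oxazaborolidine, catecholborane, PhMe, −78 °C; a stoichiometric chiral borane or a ketoreductase can be screened at this stage without risk to the polyene) to methyl (4R)-2-[bis(2,2,2-trifluoroethoxy)phosphoryl]-4-hydroxy-6-methylhept-5-enoate F3, whose enantiomeric purity is checked. F3 is lactonised (PPTS, PhMe, rt) to (5R)-3-[bis(2,2,2-trifluoroethoxy)phosphoryl]-5-(2-methylprop-1-en-1-yl)oxolan-2-one F4. F4 is then olefinated with aldehyde 10 (KN(SiMe3)2, 18-crown-6, THF, −78 °C) to give 19 directly. Z-selectivity of this cyclic phosphonate is less well established than in step 9, and the alkoxide could attack phosphorus instead of the ester.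

Step 5 (vinylogous olefination with 4). The anion of 4 may self-condense or give E/Z mixtures. The fallback forms the butenolide–diene bond by cross-coupling instead. It sets out from 8 and returns at 9. Aldehyde 8 is homologated with dimethyl (1-diazo-2-oxopropyl)phosphonate (K2CO3, MeOH, rt) to 2,2-dimethyl-3-[(3E,7E)-3,7-dimethyldeca-3,7-dien-9-yn-1-yl]oxirane F5. F5 is hydroborated with pinacolborane (Cp2Zr(H)Cl 10 mol %, Et3N, 60 °C) to 2-[(1E,3E,7E)-10-(3,3-dimethyloxiran-2-yl)-4,8-dimethyldeca-1,3,7-trien-1-yl]-4,4,5,5-tetramethyl-1,3,2-dioxaborolane F6. F6 is coupled with commercial 4-bromofuran-2(5H)-one (Pd(PPh3)4, aq K3PO4, THF, 50 °C; Suzuki–Miyaura coupling, retention of the E geometry) to give 9; phosphonate 4 and steps 1 and 2 are then not needed.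

**Further compounds**
F1 | step 8 | 4-methyl-2-(trimethylsilyloxy)penta-1,3-diene | CC(C)=CC(=C)O[Si](C)(C)C
F2 | step 8 | 1-bromo-4-methylpent-3-en-2-one | CC(C)=CC(=O)CBr
F3 | step 10 | methyl (4R)-2-[bis(2,2,2-trifluoroethoxy)phosphoryl]-4-hydroxy-6-methylhept-5-enoate | COC(=O)C(C[C@@H](O)C=C(C)C)P(=O)(OCC(F)(F)F)OCC(F)(F)F
F4 | step 10 | (5R)-3-[bis(2,2,2-trifluoroethoxy)phosphoryl]-5-(2-methylprop-1-en-1-yl)oxolan-2-one | CC(C)=C[C@H]1CC(C(=O)O1)P(=O)(OCC(F)(F)F)OCC(F)(F)F
F5 | step 5 | 2,2-dimethyl-3-[(3E,7E)-3,7-dimethyldeca-3,7-dien-9-yn-1-yl]oxirane | CC1(C)OC1CC/C(C)=C/CC/C(C)=C/C#C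
F6 | step 5 | 2-[(1E,3E,7E)-10-(3,3-dimethyloxiran-2-yl)-4,8-dimethyldeca-1,3,7-trien-1-yl]-4,4,5,5-tetramethyl-1,3,2-dioxaborolane | CC1(C)OC1CC/C(C)=C/CC/C(C)=C/C=C/B2OC(C)(C)C(C)(C)O2
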